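**Plan**

1. Rings are lettered A (terminal 3,5-dihydroxyphenyl), then B, C, D along the ether chain; E–F and G–H are the biaryl arms on the two flanking oxygens of ring D, I–J the arm on the free flanking oxygen of ring B. In rings B, C and D, C-1 carries the oxygen to the preceding ring.
2. Feature used: rings E, G and I are benzene-1,3,5-triols with the core oxygen on C-2, the aryl ring (F, H, J) on C-4 and H on C-6. Each is the enol form of a 2-aryl-4-aryloxycyclohexane-1,3,5-trione, the retron of a Claisen closure of an O-linked 3,5-dioxo ester.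
3. Cuts, in retrosynthetic order: fifteen O–CH3 bonds; in each of E, G, I the ring bond C-4–C-5 (aryl-bearing carbon to former ester carbon); the CH(O-core)–CO bond of each chain; three O–CH2 bonds to the core triol; three O-benzyl bonds; the diaryl ether bonds A–O–B, B–O–C, C–O–D.
4. Forward: ring D phenol, then C–D, B–C–D and A–B–C–D; each hindered phenol oxygen is unmasked from an aldehyde by Baeyer–Villiger oxidation and arylated by SNAr or copper catalysis. Rings F, H, J arrive preformed in the arylacetyl units; rings E, G and I close together in step 14.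
5. Stereochemistry: the target has no stereocentre; the three labile CH centres of precursor 23 become aromatic carbons.

Key step: step 14

Remarks: compounds 1, 5, 13, 16 and 19 are taken as catalogue compounds. Compound 23 is drawn in the all-keto form; it is an unassigned mixture of enol tautomers and of diastereomers at its three CH(O-aryl) centres. Steps 10 and 13 are threefold: three molecules of 16 (step 10) and three molecules of 20 (step 13) enter each molecule of product. The first molecule stands under Reactants and the second and third under "Reagents that add atoms", so that each step is balanced as written.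

**Route**

Step 1
Reactants: 1 2,6-difluoro-4-methoxybenzaldehyde
Product: 2 2,6-bis(benzyloxy)-4-methoxybenzaldehyde
Conditions: BnOH (2.4 equiv), NaH (2.5 equiv), DMF, 0 °C then 50 °C
Reagents that add atoms: benzyl alcohol, OCc1ccccc1
Why: Both C–F bonds lie ortho to the formyl group, so sodium benzyloxide should replace them in turn by nucleophilic aromatic substitution (addition–elimination), the second more slowly because the first benzyloxy group donates into the ring.

Step 2
Reactants: 2 2,6-bis(benzyloxy)-4-methoxybenzaldehyde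
Product: 4 2,6-bis(benzyloxy)-4-methoxyphenol, via ring D aryl formate 3 (not isolated)
Conditions: mCPBA (1.3 equiv), CH2Cl2, 0 °C to rt; then K2CO3 (0.2 equiv), MeOH, rt, argon
Reagents that add atoms: mCPBA, O=C(OO)c1cccc(Cl)c1
Why: Baeyer–Villiger oxidation of an electron-rich benzaldehyde, in which the trioxygenated aryl group migrates to oxygen in preference to hydrogen, followed by methanolysis of the labile aryl formate.

Step 3
Reactants: 4 2,6-bis(benzyloxy)-4-methoxyphenol; 5 4-bromo-2,6-dimethoxybenzaldehyde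
Product: 6 4-[2,6-bis(benzyloxy)-4-methoxyphenoxy]-2,6-dimethoxybenzaldehyde
Conditions: CuI (10 mol %), picolinic acid (20 mol %), K3PO4, DMSO, 90 °C, argon
Reagents that add atoms: none
Why: Copper-catalysed Ullmann diaryl ether synthesis, in which a bromide that is para to a formyl group and free of ortho substituents should accept the 2,6-dialkoxyphenoxide under ligated-copper conditions suited to ortho-substituted phenols.

Step 4
Reactants: 6 4-[2,6-bis(benzyloxy)-4-methoxyphenoxy]-2,6-dimethoxybenzaldehyde
Product: 8 4-[2,6-bis(benzyloxy)-4-methoxyphenoxy]-2,6-dimethoxyphenol, via ring C aryl formate 7 (not isolated)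
Conditions: mCPBA (1.3 equiv), CH2Cl2, 0 °C to rt; then K2CO3 (0.2 equiv), MeOH, rt, argon
Reagents that add atoms: mCPBA, O=C(OO)c1cccc(Cl)c1
Why: Baeyer–Villiger oxidation of the 2,6-dimethoxy-4-aryloxybenzaldehyde with aryl migration, then formate methanolysis, which turns the formyl carbon of ring C into the hindered phenol carbon C-1.

Step 5
Reactants: 8 4-[2,6-bis(benzyloxy)-4-methoxyphenoxy]-2,6-dimethoxyphenol; 1 2,6-difluoro-4-methoxybenzaldehyde
Product: 9 2-{4-[2,6-bis(benzyloxy)-4-methoxyphenoxy]-2,6-dimethoxyphenoxy}-6-fluoro-4-methoxybenzaldehyde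
Conditions: K2CO3, DMF, 70 °C, argon, aldehyde 1 in twofold excess
Reagents that add atoms: none
Why: Nucleophilic aromatic substitution of a fluoride ortho to the formyl group by the hindered phenoxide, kept at one substitution because the new aryloxy group deactivates the second C–F bond and the difluoride is in excess.

Step 6
Reactants: 9 2-{4-[2,6-bis(benzyloxy)-4-methoxyphenoxy]-2,6-dimethoxyphenoxy}-6-fluoro-4-methoxybenzaldehyde
Product: 10 2-(benzyloxy)-6-{4-[2,6-bis(benzyloxy)-4-methoxyphenoxy]-2,6-dimethoxyphenoxy}-4-methoxybenzaldehyde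
Conditions: BnOH (1.5 equiv), NaH (1.6 equiv), DMF, 0 °C to rt
Reagents that add atoms: benzyl alcohol, OCc1ccccc1
Why: Nucleophilic aromatic substitution of the remaining ortho fluoride by benzyloxide, fluoride being a far better nucleofuge in addition–elimination than the neighbouring hindered aryloxide.

Step 7
Reactants: 10 2-(benzyloxy)-6-{4-[2,6-bis(benzyloxy)-4-methoxyphenoxy]-2,6-dimethoxyphenoxy}-4-methoxybenzaldehyde
Product: 12 2-(benzyloxy)-6-{4-[2,6-bis(benzyloxy)-4-methoxyphenoxy]-2,6-dimethoxyphenoxy}-4-methoxyphenol, via ring B aryl formate 11 (not isolated)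
Conditions: mCPBA (1.3 equiv), CH2Cl2, 0 °C to rt; then K2CO3 (0.2 equiv), MeOH, rt, argon
Reagents that add atoms: mCPBA, O=C(OO)c1cccc(Cl)c1
Why: Baeyer–Villiger oxidation with migration of the tetra-oxygenated aryl group, then formate methanolysis, which unmasks the central oxygen of ring B.

Step 8
Reactants: 12 2-(benzyloxy)-6-{4-[2,6-bis(benzyloxy)-4-methoxyphenoxy]-2,6-dimethoxyphenoxy}-4-methoxyphenol; 13 1-iodo-3,5-dimethoxybenzene
Product: 14 ring A–B–C–D tribenzyl ether: 1-(benzyloxy)-3-{4-[2,6-bis(benzyloxy)-4-methoxyphenoxy]-2,6-dimethoxyphenoxy}-2-(3,5-dimethoxyphenoxy)-5-methoxybenzene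
Conditions: CuI (20 mol %), picolinic acid (40 mol %), K3PO4, DMSO, 100 °C, argon
Reagents that add atoms: none
Why: Copper-catalysed Ullmann diaryl ether synthesis, in which an aryl iodide without ortho substituents is paired with the doubly ortho-substituted phenoxide so that the crowding sits on one partner only.

Step 9
Reactants: 14 ring A–B–C–D tribenzyl ether
Product: 15 core triol: 3-[4-(2,6-dihydroxy-4-methoxyphenoxy)-2,6-dimethoxyphenoxy]-2-(3,5-dimethoxyphenoxy)-5-methoxyphenol
Conditions: H2 (1 atm), Pd/C (10 %), EtOAc–MeOH, rt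
Reagents that add atoms: none
Why: Catalytic hydrogenolysis cleaves the three benzyl ethers and leaves methyl ethers and diaryl ethers untouched.

Step 10
Reactants: 15 core triol; 16 methyl 4-chloro-3-oxobutanoate (3 equiv)
Product: 17 core tris(keto ester): 15 with each OH converted into OCH2C(=O)CH2CO2Me
Conditions: NaH (7 equiv), THF–DMF, 0 °C to 50 °C, 16 charged in slight excess (3.6 equiv); then dilute HCl
Reagents that add atoms: methyl 4-chloro-3-oxobutanoate (second equivalent), COC(=O)CC(=O)CCl; methyl 4-chloro-3-oxobutanoate (third equivalent), ClCC(=O)CC(=O)OC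
Why: Williamson ether synthesis, in which each of the three sodium phenoxides displaces the primary chloride of one molecule of 16 (SN2) while the keto ester is held as its sodium enolate, so that its acidic methylene does not quench the phenoxides.

Step 11
Reactants: 17 core tris(keto ester)
Product: 18 core tris(silyl enol ether): each chain is OCH2C(OSiMe3)=CHCO2Me, enol ether geometry unassigned
Conditions: Me3SiCl (4.5 equiv), Et3N (5 equiv), toluene, rt; filtered under argon
Reagents that add atoms: chlorotrimethylsilane, C[Si](C)(C)Cl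
Why: Silyl enol ether formation by soft enolisation, the acidic β-keto ester methylene being removed by Et3N and the enolate silylated on oxygen.

Step 12
Reactants: 19 (2,4,6-trimethoxyphenyl)acetic acid
Product: 20 (2,4,6-trimethoxyphenyl)acetyl chloride
Conditions: (COCl)2, DMF (cat.), CH2Cl2, 0 °C to rt; evaporated and used crude
Reagents that add atoms: oxalyl chloride, O=C(Cl)C(=O)Cl
Why: Acid chloride formation through the Vilsmeier-type chloroiminium species, mild enough for the electron-rich arene.

Step 13
Reactants: 18 core tris(silyl enol ether); 20 (2,4,6-trimethoxyphenyl)acetyl chloride (3 equiv)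
Product: 23 core tris(triketide ester): each chain is OCH[C(=O)CH2Ar]C(=O)CH2CO2Me (Ar = 2,4,6-trimethoxyphenyl), via hexasilyl tris(diene) 21 (not isolated), via trisilyl acylation adduct 22 (not isolated)
Conditions: LiN(iPr)2 (3.6 equiv), THF, −78 °C, then Me3SiCl (4 equiv), −78 °C to rt; solvent changed to CH2Cl2 and LiCl filtered off under argon; 20 charged in slight excess (3.6 equiv), −78 °C to rt; aqueous NaHCO3, then 1 M HCl
Reagents that add atoms: chlorotrimethylsilane, C[Si](C)(C)Cl; (2,4,6-trimethoxyphenyl)acetyl chloride (second equivalent), COc1cc(OC)c(CC(=O)Cl)c(OC)c1; (2,4,6-trimethoxyphenyl)acetyl chloride (third equivalent), O=C(Cl)Cc1c(OC)cc(OC)cc1OC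
Why: γ-Deprotonation and O-silylation of each β-silyloxy enoate should give the 1,3-bis(silyloxy)-1,3-diene (the silyl groups appear only in 21 and 22), whose terminal aryloxy-bearing carbon is acylated by one molecule of the acid chloride per chain without added Lewis acid (Mukaiyama-type C-acylation of a silyl dienol ether), so that the three 3,5-dioxo ester chains are built without a hexa-anion of the substrate.

Step 14
Reactants: 23 core tris(triketide ester)
Product: 24 decamer pentadecamethyl ether: rings E, G and I as free benzene-1,3,5-triols, all other oxygens methylated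
Conditions: Mg(OMe)2 (12 equiv), MeOH–THF, reflux, argon; then 1 M HCl, 0 °C
Reagents that add atoms: none
Why: Mg(OMe)2 holds each chain as a magnesium chelate of its 1,3-dicarbonyl units and reversibly removes a proton from the benzylic C-6, which adds to the ester carbonyl C-1 and expels methoxide; the resulting 2-aryl-4-aryloxycyclohexane-1,3,5-trione tautomerises to the benzene-1,3,5-triol. The closest known reaction type is the base-mediated Claisen (Dieckmann-type) cyclisation of 3,5-dioxoalkanoates and higher polyketo esters to cyclohexane-1,3,5-triones and phloroglucinols. Rings E, G and I each close 6-exo-trig, C-6 attacking a carbonyl whose C=O lies outside the new ring, and no other carbon of a chain can form a ring larger than four members with a carbonyl of the same chain. No stereocentre is formed, and the three CH(O-aryl) centres of 23 end as aromatic carbons. The selectivity required is C- over O-acylation (the C-5 enol oxygen would give a 4-hydroxy-2-pyranone): magnesium binds the enol oxygens, methoxide reopens any lactone, and only the carbocycle leaves the equilibrium by aromatisation. The substrate is suited because the crowded aryl–O bonds and the tetra-ortho-oxygenated biaryl bonds already exist as O–CH and CH2–aryl bonds before rings E, G and I are made.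

Step 15
Reactants: 24 decamer pentadecamethyl ether
Product: 25 CNP0294555.0 (target)
Conditions: BBr3 (45 equiv), CH2Cl2, −78 °C to rt, argon; then H2O, 0 °C
Reagents that add atoms: none
Why: Lewis acid-mediated cleavage of all fifteen aryl methyl ethers through aryloxyboron bromides and bromomethane, while the diaryl ether and biaryl bonds offer no carbon open to bromide attack.

**Compound list**

1 | 2,6-difluoro-4-methoxybenzaldehyde | COc1cc(F)c(C=O)c(F)c1 | starting material
2 | 2,6-bis(benzyloxy)-4-methoxybenzaldehyde | COc1cc(OCc2ccccc2)c(C=O)c(OCc2ccccc2)c1 | intermediate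
3 | 2,6-bis(benzyloxy)-4-methoxyphenyl formate (ring D aryl formate) | COc1cc(OCc2ccccc2)c(OC=O)c(OCc2ccccc2)c1 | intermediate (not isolated)
4 | 2,6-bis(benzyloxy)-4-methoxyphenol | COc1cc(OCc2ccccc2)c(O)c(OCc2ccccc2)c1 | intermediate
5 | 4-bromo-2,6-dimethoxybenzaldehyde | COc1cc(Br)cc(OC)c1C=O | starting material
6 | 4-[2,6-bis(benzyloxy)-4-methoxyphenoxy]-2,6-dimethoxybenzaldehyde | COc1cc(OCc2ccccc2)c(Oc2cc(OC)c(C=O)c(OC)c2)c(OCc2ccccc2)c1 | intermediate
7 | 4-[2,6-bis(benzyloxy)-4-methoxyphenoxy]-2,6-dimethoxyphenyl formate (ring C aryl formate) | COc1cc(OCc2ccccc2)c(Oc2cc(OC)c(OC=O)c(OC)c2)c(OCc2ccccc2)c1 | intermediate (not isolated)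
8 | 4-[2,6-bis(benzyloxy)-4-methoxyphenoxy]-2,6-dimethoxyphenol | COc1cc(OCc2ccccc2)c(Oc2cc(OC)c(O)c(OC)c2)c(OCc2ccccc2)c1 | intermediate
9 | 2-{4-[2,6-bis(benzyloxy)-4-methoxyphenoxy]-2,6-dimethoxyphenoxy}-6-fluoro-4-methoxybenzaldehyde | COc1cc(F)c(C=O)c(Oc2c(OC)cc(Oc3c(OCc4ccccc4)cc(OC)cc3OCc3ccccc3)cc2OC)c1 | intermediate
10 | 2-(benzyloxy)-6-{4-[2,6-bis(benzyloxy)-4-methoxyphenoxy]-2,6-dimethoxyphenoxy}-4-methoxybenzaldehyde | COc1cc(OCc2ccccc2)c(C=O)c(Oc2c(OC)cc(Oc3c(OCc4ccccc4)cc(OC)cc3OCc3ccccc3)cc2OC)c1 | intermediate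
11 | 2-(benzyloxy)-6-{4-[2,6-bis(benzyloxy)-4-methoxyphenoxy]-2,6-dimethoxyphenoxy}-4-methoxyphenyl formate (ring B aryl formate) | COc1cc(OCc2ccccc2)c(OC=O)c(Oc2c(OC)cc(Oc3c(OCc4ccccc4)cc(OC)cc3OCc3ccccc3)cc2OC)c1 | intermediate (not isolated)
12 | 2-(benzyloxy)-6-{4-[2,6-bis(benzyloxy)-4-methoxyphenoxy]-2,6-dimethoxyphenoxy}-4-methoxyphenol | COc1cc(OCc2ccccc2)c(O)c(Oc2c(OC)cc(Oc3c(OCc4ccccc4)cc(OC)cc3OCc3ccccc3)cc2OC)c1 | intermediate
13 | 1-iodo-3,5-dimethoxybenzene | COc1cc(I)cc(OC)c1 | starting material
14 | ring A–B–C–D tribenzyl ether (benzyloxy on ring B C-6 and ring D C-2 and C-6, all other oxygens methylated) | COc1cc(OC)cc(Oc2c(Oc3c(OC)cc(Oc4c(OCc5ccccc5)cc(OC)cc4OCc4ccccc4)cc3OC)cc(OC)cc2OCc2ccccc2)c1 | intermediate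
15 | core triol (OH on ring B C-6 and ring D C-2 and C-6) | COc1cc(OC)cc(Oc2c(Oc3c(OC)cc(Oc4c(O)cc(OC)cc4O)cc3OC)cc(OC)cc2O)c1 | intermediate
16 | methyl 4-chloro-3-oxobutanoate (methyl 4-chloroacetoacetate) | COC(=O)CC(=O)CCl | starting material
17 | core tris(keto ester), each chain OCH2C(=O)CH2CO2Me | COc1cc(OC)cc(Oc2c(Oc3c(OC)cc(Oc4c(OCC(=O)CC(=O)OC)cc(OC)cc4OCC(=O)CC(=O)OC)cc3OC)cc(OC)cc2OCC(=O)CC(=O)OC)c1 | intermediate
18 | core tris(silyl enol ether), each chain OCH2C(OSiMe3)=CHCO2Me, geometry unassigned | COc1cc(OC)cc(Oc2c(Oc3c(OC)cc(Oc4c(OCC(O[Si](C)(C)C)=CC(=O)OC)cc(OC)cc4OCC(O[Si](C)(C)C)=CC(=O)OC)cc3OC)cc(OC)cc2OCC(O[Si](C)(C)C)=CC(=O)OC)c1 | intermediate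
19 | (2,4,6-trimethoxyphenyl)acetic acid | COc1cc(OC)c(CC(=O)O)c(OC)c1 | starting material
20 | (2,4,6-trimethoxyphenyl)acetyl chloride | COc1cc(OC)c(CC(=O)Cl)c(OC)c1 | intermediate
21 | hexasilyl tris(diene), each chain OCH=C(OSiMe3)CH=C(OMe)OSiMe3, geometry unassigned | COc1cc(OC)cc(Oc2c(Oc3c(OC)cc(Oc4c(OC=C(O[Si](C)(C)C)C=C(OC)O[Si](C)(C)C)cc(OC)cc4OC=C(O[Si](C)(C)C)C=C(OC)O[Si](C)(C)C)cc3OC)cc(OC)cc2OC=C(O[Si](C)(C)C)C=C(OC)O[Si](C)(C)C)c1 | intermediate (not isolated)
22 | trisilyl acylation adduct, each chain OCH[C(=O)CH2Ar]C(OSiMe3)=CHCO2Me, Ar = 2,4,6-trimethoxyphenyl, CH centres and geometry unassigned | COc1cc(OC)cc(Oc2c(Oc3c(OC)cc(Oc4c(OC(C(=O)Cc5c(OC)cc(OC)cc5OC)C(O[Si](C)(C)C)=CC(=O)OC)cc(OC)cc4OC(C(=O)Cc4c(OC)cc(OC)cc4OC)C(O[Si](C)(C)C)=CC(=O)OC)cc3OC)cc(OC)cc2OC(C(=O)Cc2c(OC)cc(OC)cc2OC)C(O[Si](C)(C)C)=CC(=O)OC)c1 | intermediate (not isolated)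
23 | core tris(triketide ester), each chain OCH[C(=O)CH2Ar]C(=O)CH2CO2Me, three labile CH centres unassigned | COc1cc(OC)cc(Oc2c(Oc3c(OC)cc(Oc4c(OC(C(=O)Cc5c(OC)cc(OC)cc5OC)C(=O)CC(=O)OC)cc(OC)cc4OC(C(=O)Cc4c(OC)cc(OC)cc4OC)C(=O)CC(=O)OC)cc3OC)cc(OC)cc2OC(C(=O)Cc2c(OC)cc(OC)cc2OC)C(=O)CC(=O)OC)c1 | intermediate
24 | decamer pentadecamethyl ether (rings E, G, I free triols; rings A, B, C, D, F, H, J fully O-methylated) | COc1cc(OC)cc(Oc2c(Oc3c(OC)cc(Oc4c(Oc5c(O)cc(O)c(-c6c(OC)cc(OC)cc6OC)c5O)cc(OC)cc4Oc4c(O)cc(O)c(-c5c(OC)cc(OC)cc5OC)c4O)cc3OC)cc(OC)cc2Oc2c(O)cc(O)c(-c3c(OC)cc(OC)cc3OC)c2O)c1 | intermediate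
25 | CNP0294555.0 | Oc1cc(O)cc(Oc2c(Oc3c(O)cc(Oc4c(Oc5c(O)cc(O)c(-c6c(O)cc(O)cc6O)c5O)cc(O)cc4Oc4c(O)cc(O)c(-c5c(O)cc(O)cc5O)c4O)cc3O)cc(O)cc2Oc2c(O)cc(O)c(-c3c(O)cc(O)cc3O)c2O)c1 | target

**Count**

Total steps: 15. Longest linear sequence: 14 steps (steps 1–11 and 13–15, from 1 to 25); step 12 is a one-step side branch.

**Steps most likely to fail**

Step 14. The C–C closure may lag, because the benzylic carbon is the least acidic and most crowded carbon of each chain and the ester sits next to an enolised methylene. Lactonisation through the C-5 enol oxygen or retro-Claisen loss of the arylacetyl group could then take over, and to a different extent on the three arms. The fallback folds the isomeric triketide, in which the aryl-bearing carbon is the central, doubly activated carbon and an unhindered aryloxymethylene closes the ring. It sets out from 15 and comes back at 24. Threefold O-alkylation of 15 with methyl bromoacetate (K2CO3, acetone, reflux) should give the core tris(methyl aryloxyacetate) F1. Separately, 20 and the lithium enolate of methyl acetate (LiN(SiMe3)2, THF, −78 °C) should give methyl 3-oxo-4-(2,4,6-trimethoxyphenyl)butanoate F2. The dianion of F2 (NaH, then n-BuLi, THF, 0 °C, about 7 equiv) is then acylated at its benzylic γ-carbon by the three ester groups of F1 (ester acylation of a β-keto ester dianion) to give the isomeric core tris(triketide ester) F3, with chains OCH2C(=O)CH(Ar)C(=O)CH2CO2Me. Here the polyanion burden lies on the small partner. Mg(OMe)2 in MeOH–THF at reflux should then close each ring by Claisen attack of the O–CH2 carbon on the ester, which leads to the same triols and hence to 24.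

Step 13. Threefold acylation may stop short, through protodesilylation of the moisture-sensitive hexasilyl tris(diene) before it meets the acid chloride or through loss of the acid chloride as ketene-derived material. The fallback uses lithium dianions and an amide electrophile; it sets out from 17 and comes back at 23. Acid chloride 20 with N,O-dimethylhydroxylamine hydrochloride and Et3N in CH2Cl2 should give N-methoxy-N-methyl-2-(2,4,6-trimethoxyphenyl)acetamide F4. Sixfold deprotonation of 17 (LiN(iPr)2, 6.6 equiv, THF, −78 to 0 °C) gives the three α,γ-dianions, which add through their aryloxy-bearing γ-carbons to F4 (3.6 equiv, −78 to 0 °C). The chelated tetrahedral adducts should persist until the aqueous NH4Cl quench, so the acidic product does not consume unreacted dianion, and 23 results directly.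

Step 10. The alkylation may stall after one or two ether bonds while the chloro keto ester is consumed by base-induced self-condensation. The fallback uses an electrophile without acidic hydrogens; it sets out from 15 and comes back at 17. Alkylation of 15 with methyl (E)-4-chloro-3-methoxybut-2-enoate (K2CO3, DMF, 60 °C) should give the core tris[(E)-3-methoxybut-2-enoate] ether F5 by clean SN2 at the allylic chloride. Hydrolysis of the three enol ethers (2 M HCl, THF, 40 °C) then gives 17.

**Further compounds**

F1 | step 14 | core tris(methyl aryloxyacetate), 15 with each OH converted into OCH2CO2Me | COc1cc(OC)cc(Oc2c(Oc3c(OC)cc(Oc4c(OCC(=O)OC)cc(OC)cc4OCC(=O)OC)cc3OC)cc(OC)cc2OCC(=O)OC)c1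
F2 | step 14 | methyl 3-oxo-4-(2,4,6-trimethoxyphenyl)butanoate | COC(=O)CC(=O)Cc1c(OC)cc(OC)cc1OC
F3 | step 14 | isomeric core tris(triketide ester), each chain OCH2C(=O)CH(Ar)C(=O)CH2CO2Me, Ar = 2,4,6-trimethoxyphenyl, CH centres unassigned | COc1cc(OC)cc(Oc2c(Oc3c(OC)cc(Oc4c(OCC(=O)C(c5c(OC)cc(OC)cc5OC)C(=O)CC(=O)OC)cc(OC)cc4OCC(=O)C(c4c(OC)cc(OC)cc4OC)C(=O)CC(=O)OC)cc3OC)cc(OC)cc2OCC(=O)C(c2c(OC)cc(OC)cc2OC)C(=O)CC(=O)OC)c1
F4 | step 13 | N-methoxy-N-methyl-2-(2,4,6-trimethoxyphenyl)acetamide | CON(C)C(=O)Cc1c(OC)cc(OC)cc1OC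
F5 | step 10 | core tris[(E)-3-methoxybut-2-enoate] ether, each chain OCH2C(OMe)=CHCO2Me with E geometry | COc1cc(OC)cc(Oc2c(Oc3c(OC)cc(Oc4c(OC/C(OC)=C\C(=O)OC)cc(OC)cc4OC/C(OC)=C\C(=O)OC)cc3OC)cc(OC)cc2OC/C(OC)=C\C(=O)OC)c1
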